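## Plan

1. Germacrane numbering is used: ring C1–C10, C11/C12/C13 on C7, ester carbon C14 on C10, methyl C15 on C4. The target is 6R,7R,8R, with C1=C10 E by rule (cis within the ring) and C4=C5 E (trans within the ring).
2. Retrosynthesis: remove the C8 methacrylate and the C13 methylene, open the lactone at O–C12, cut C5–C6 together with C4–C15, then cut C1=C10, C9–C10 and C7–C11.
3. Enabling feature: C15–C4=C5–C6(O) in the ten-membered ring is an E-trisubstituted allylic alcohol with methyl and carbinol carbon cis on the olefin, which is what syn addition of CH3 and an aldehyde carbon across a terminal C4≡C5 alkyne leaves behind.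
4. Forward: the chain is joined at C7–C11 (malate alkylation), C9–C10 (phosphonate alkylation) and C1=C10 (olefination with 4-pentynal); then the ten-membered carbocycle closes, then the γ-lactone, then the exo-methylene and the C8 ester follow.
5. Stereochemistry: C8 comes from dimethyl (S)-malate, C7 from anti alkylation of its dianion, C6 from Felkin–Anh addition under C7 control during ring closure; C4=C5 geometry follows from the cis-addition mechanism and C1=C10 geometry from the olefination.

Key step: step 12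

Remark: metal enolates and phosphonate carbanions made by deprotonation are treated as the reacting form of the numbered compound and carry no number; covalent intermediates carried on in the same flask are numbered.

## Route

Step 1
Reactants: 1 dimethyl (S)-malate; 2 tert-butyl bromoacetate
Product: 3 dimethyl (2S,3R)-2-hydroxy-3-(2-tert-butoxy-2-oxoethyl)butanedioate
Conditions: LiN(SiMe3)2 (2.2 equiv), THF, −78 → −20 °C; then 2, −78 → −10 °C; aq. NH4Cl
Reagents that add atoms: none
Why: Fráter–Seebach alkylation, in which the chelated dilithium alkoxide–enolate of the β-hydroxy ester is alkylated at C7 on the face away from the C9 ester group, should give the 2,3-anti (2S,3R) isomer and so set C7 against C8.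

Step 2
Reactants: 3 dimethyl (2S,3R)-2-hydroxy-3-(2-tert-butoxy-2-oxoethyl)butanedioate
Product: 4 4-tert-butyl 1-methyl (2R)-2-[(1S)-1,2-dihydroxyethyl]butanedioate
Conditions: BH3·SMe2 (1.05 equiv), NaBH4 (5 mol %), THF, 0 °C → rt; MeOH quench; used at once
Reagents that add atoms: none
Why: hydroxyl-directed borane reduction, in which the oxyborane at the C8 hydroxyl delivers hydride through a five-membered chelate only to the neighbouring α-hydroxy ester (C9), should leave the C6 methyl ester and the tert-butyl ester untouched.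

Step 3
Reactants: 4 4-tert-butyl 1-methyl (2R)-2-[(1S)-1,2-dihydroxyethyl]butanedioate
Product: 5 4-tert-butyl 1-methyl (2R)-2-[(1S)-1,2-bis(tert-butyldimethylsilyloxy)ethyl]butanedioate
Conditions: TBSOTf (2.4 equiv), 2,6-lutidine, CH2Cl2, −78 → 0 °C
Reagents that add atoms: tert-butyldimethylsilyl triflate, CC(C)(C)[Si](C)(C)OS(=O)(=O)C(F)(F)F
Why: silylation of a 1,2-diol with a silyl triflate is fast enough at low temperature to outrun lactonisation of the primary hydroxyl onto the C6 ester and to spare the tert-butyl ester.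

Step 4
Reactants: 5 4-tert-butyl 1-methyl (2R)-2-[(1S)-1,2-bis(tert-butyldimethylsilyloxy)ethyl]butanedioate
Product: 6 tert-butyl (3S,4S)-4,5-bis(tert-butyldimethylsilyloxy)-3-(hydroxymethyl)pentanoate
Conditions: LiBH4 (2 equiv), MeOH (1 equiv), THF, 0 °C → rt
Reagents that add atoms: none
Why: LiBH4 reduces methyl esters and leaves tert-butyl esters, so only C6 should go to the primary alcohol, and a γ-hydroxy tert-butyl ester does not lactonise without acid.

Step 5
Reactants: 6 tert-butyl (3S,4S)-4,5-bis(tert-butyldimethylsilyloxy)-3-(hydroxymethyl)pentanoate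
Product: 7 tert-butyl (3S,4S)-3-(acetoxymethyl)-4,5-bis(tert-butyldimethylsilyloxy)pentanoate
Conditions: Ac2O, pyridine, DMAP (cat.), CH2Cl2, 0 °C → rt
Reagents that add atoms: acetic anhydride, CC(=O)OC(C)=O
Why: standard acylation; the C6 oxygen is held as an acetate because an ester oxygen, unlike an ether oxygen, should not attack the C9 triflate made in step 7.

Step 6
Reactants: 7 tert-butyl (3S,4S)-3-(acetoxymethyl)-4,5-bis(tert-butyldimethylsilyloxy)pentanoate
Product: 8 tert-butyl (3S,4S)-3-(acetoxymethyl)-4-(tert-butyldimethylsilyloxy)-5-hydroxypentanoate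
Conditions: HF·pyridine, pyridine, THF, 0 °C
Reagents that add atoms: none
Why: buffered HF·pyridine cleaves a primary TBS ether much faster than a secondary one, which should free the C9 hydroxyl alone.

Step 7
Reactants: 8 tert-butyl (3S,4S)-3-(acetoxymethyl)-4-(tert-butyldimethylsilyloxy)-5-hydroxypentanoate; 9 trimethyl phosphonoacetate
Product: 11 1-tert-butyl 7-methyl (3S,4R)-3-(acetoxymethyl)-4-(tert-butyldimethylsilyloxy)-6-(dimethoxyphosphoryl)heptanedioate (both C6 epimers), via primary triflate 10 (not isolated)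
Conditions: Tf2O, 2,6-lutidine, CH2Cl2, −78 °C; then transferred cold into NaCH(CO2Me)P(O)(OMe)2 (3 equiv, from 9 and NaH), THF/DMF, −78 → 0 °C
Reagents that add atoms: none
Why: SN2 alkylation of a stabilised phosphonate carbanion by a primary triflate, the leaving group that keeps a β-branched β-silyloxy carbon reactive at low temperature, should form C9–C10, with excess anion holding back dialkylation.

Step 8
Reactants: 12 4-pentyn-1-ol
Product: 13 4-pentynal
Conditions: Dess–Martin periodinane, NaHCO3, CH2Cl2, 0 °C → rt; used as a dried solution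
Reagents that add atoms: none
Why: Dess–Martin oxidation takes a primary alcohol to the aldehyde without touching the terminal alkyne.

Step 9
Reactants: 11 1-tert-butyl 7-methyl (3S,4R)-3-(acetoxymethyl)-4-(tert-butyldimethylsilyloxy)-6-(dimethoxyphosphoryl)heptanedioate; 13 4-pentynal
Product: 14 1-tert-butyl 7-methyl (3S,4R,6E)-3-(acetoxymethyl)-4-(tert-butyldimethylsilyloxy)-6-(pent-4-yn-1-ylidene)heptanedioate
Conditions: NaH, THF, 0 °C; then 13, 0 °C → rt
Reagents that add atoms: none
Why: Horner–Wadsworth–Emmons olefination of an α-alkyl phosphonoacetate with an unbranched aldehyde under thermodynamic control should favour the E enoate, with the ester trans to the C2 chain as the ring-cis C1=C10 olefin requires.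

Step 10
Reactants: 14 1-tert-butyl 7-methyl (3S,4R,6E)-3-(acetoxymethyl)-4-(tert-butyldimethylsilyloxy)-6-(pent-4-yn-1-ylidene)heptanedioate
Product: 15 1-tert-butyl 7-methyl (3S,4R,6E)-4-(tert-butyldimethylsilyloxy)-3-(hydroxymethyl)-6-(pent-4-yn-1-ylidene)heptanedioate
Conditions: K2CO3 (0.3 equiv), MeOH, 0 °C
Reagents that add atoms: none
Why: methanolysis of a primary acetate is mild enough for the methyl enoate, the tert-butyl ester, the silyl ether and the alkyne.

Step 11
Reactants: 15 1-tert-butyl 7-methyl (3S,4R,6E)-4-(tert-butyldimethylsilyloxy)-3-(hydroxymethyl)-6-(pent-4-yn-1-ylidene)heptanedioate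
Product: 16 1-tert-butyl 7-methyl (3R,4R,6E)-4-(tert-butyldimethylsilyloxy)-3-formyl-6-(pent-4-yn-1-ylidene)heptanedioate
Conditions: Dess–Martin periodinane, NaHCO3, CH2Cl2, 0 °C → rt; used without storage
Reagents that add atoms: none
Why: buffered Dess–Martin oxidation should give the α-branched β-silyloxy aldehyde without epimerisation at C7 or β-elimination.

Step 12
Reactants: 16 1-tert-butyl 7-methyl (3R,4R,6E)-4-(tert-butyldimethylsilyloxy)-3-formyl-6-(pent-4-yn-1-ylidene)heptanedioate; 17 dimethylzinc
Product: 19 methyl (1(10)E,4E,6R,7S,8R)-8-(tert-butyldimethylsilyloxy)-6-hydroxy-4-methyl-7-(2-tert-butoxy-2-oxoethyl)cyclodeca-1(10),4-diene-10-carboxylate (germacrane locants), via methylzinc alkoxide 18 (not isolated)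
Conditions: Ni(cod)2 (20 mol %) and IMes (1,3-dimesitylimidazol-2-ylidene, 20 mol %) premixed, ZnMe2 (3 equiv), toluene/THF, 16 added by syringe pump over 8 h to 2 mM, rt; aq. NH4Cl
Reagents that add atoms: none
Why: Proposed new method: zerovalent nickel bound to the small carbene IMes should couple the terminal alkyne and the C6 aldehyde oxidatively to an oxanickelacyclopentene (new C5–C6 bond, nickel on C4), after which methyl passes from zinc to nickel and C4–C15 reductive elimination releases methylzinc alkoxide 18 with methyl and C6 cis on the olefin, hence E and ring-trans. The closest known reactions are nickel-catalysed alkylative cyclisations of ynals with organozincs to five- and six-membered rings and nickel–carbene reductive macrocyclisations of ynals with silanes; their union in a ten-membered closure has not been shown. The ring closes in the endo mode at the alkyne (10-endo, both alkyne carbons inside the ring), which a small ligand favours because it lets the aldehyde carbon bond to the unhindered terminal alkyne carbon. C6 is set by C7 in a Felkin–Anh sense, with the C8 branch anti to the incoming C5 and the 1,3-anti preference of the β-silyloxy group acting in the same direction, which should give 6R, the configuration the trans-fused lactone needs. The step needs methylation and not reduction, secured because a nickel-bound methyl has no β-hydrogen, and it needs the alkyne to take the aldehyde and not the enoate, which the α-branched trisubstituted enoate on a two-carbon tether (too short for a nickelacycle) and slow addition at high dilution should secure.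

Step 13
Reactants: 19 methyl (1(10)E,4E,6R,7S,8R)-8-(tert-butyldimethylsilyloxy)-6-hydroxy-4-methyl-7-(2-tert-butoxy-2-oxoethyl)cyclodeca-1(10),4-diene-10-carboxylate
Product: 20 methyl (1(10)E,4E,6R,7S,8R)-8-(tert-butyldimethylsilyloxy)-13-norgermacra-1(10),4-dien-12,6-olid-14-oate
Conditions: TsOH·H2O (0.2 equiv), CH2Cl2, 0 °C → rt
Reagents that add atoms: none
Why: acid-catalysed lactonisation of a γ-hydroxy tert-butyl ester (5-exo acyl substitution with loss of tert-butanol) should give the trans-fused lactone because C6 and C7 are already set, while catalytic acid in a non-nucleophilic solvent should spare the silyl ether and the allylic C6–O bond.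

Step 14
Reactants: 20 methyl (1(10)E,4E,6R,7S,8R)-8-(tert-butyldimethylsilyloxy)-13-norgermacra-1(10),4-dien-12,6-olid-14-oate
Product: 21 methyl (1(10)E,4E,6R,7S,8R)-8-(tert-butyldimethylsilyloxy)-13-(dimethylamino)-11,13-dihydrogermacra-1(10),4-dien-12,6-olid-14-oate (C11 epimers)
Conditions: LiN(SiMe3)2 (1.2 equiv), THF, −78 °C; then Eschenmoser's salt (CH2=NMe2+ I−, 3 equiv), −78 → 0 °C
Reagents that add atoms: Eschenmoser's salt (N,N-dimethylmethyleneiminium iodide), C=[N+](C)C.[I-]
Why: Mannich reaction of the lactone lithium enolate with the iminium salt should work because the saturated lactone α-CH2 is deprotonated kinetically ahead of the γ-CH2 of the E-enoate.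

Step 15
Reactants: 21 methyl (1(10)E,4E,6R,7S,8R)-8-(tert-butyldimethylsilyloxy)-13-(dimethylamino)-11,13-dihydrogermacra-1(10),4-dien-12,6-olid-14-oate
Product: 23 methyl (1(10)E,4E,6R,7S,8R)-8-(tert-butyldimethylsilyloxy)germacra-1(10),4,11(13)-trien-12,6-olid-14-oate, via trimethylammonium iodide 22 (not isolated)
Conditions: MeI, MeOH, rt; then sat. aq. NaHCO3, EtOAc, rt
Reagents that add atoms: none
Why: quaternisation of the amine and E1cB loss of trimethylamine from the β-ammonio lactone is the standard route to an α-methylene γ-lactone and removes the C11 stereocentre.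

Step 16
Reactants: 23 methyl (1(10)E,4E,6R,7S,8R)-8-(tert-butyldimethylsilyloxy)germacra-1(10),4,11(13)-trien-12,6-olid-14-oate
Product: 24 methyl (1(10)E,4E,6R,7R,8R)-8-hydroxygermacra-1(10),4,11(13)-trien-12,6-olid-14-oate
Conditions: HF·pyridine, THF, 0 °C → rt
Reagents that add atoms: none
Why: fluoride cleavage of the secondary TBS ether under acidic buffered conditions should not add a nucleophile to the α-methylene lactone.

Step 17
Reactants: 24 methyl (1(10)E,4E,6R,7R,8R)-8-hydroxygermacra-1(10),4,11(13)-trien-12,6-olid-14-oate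
Product: 25 methyl (1(10)E,4E,6R,7R,8R)-8-(methacryloyloxy)germacra-1(10),4,11(13)-trien-12,6-olid-14-oate (CNP0317149.1)
Conditions: methacrylic anhydride, Et3N, DMAP (cat.), CH2Cl2, 0 °C → rt
Reagents that add atoms: methacrylic anhydride, CC(=C)C(=O)OC(=O)C(C)=C
Why: DMAP-catalysed acyl transfer (Steglich-type acylation) should esterify the C8 secondary alcohol with retention at C8.

## Compound list

1 | dimethyl (S)-malate | COC(=O)C[C@H](O)C(=O)OC | starting material
2 | tert-butyl bromoacetate | BrCC(=O)OC(C)(C)C | starting material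
3 | dimethyl (2S,3R)-2-hydroxy-3-(2-tert-butoxy-2-oxoethyl)butanedioate | COC(=O)[C@H](CC(=O)OC(C)(C)C)[C@H](O)C(=O)OC | intermediate
4 | 4-tert-butyl 1-methyl (2R)-2-[(1S)-1,2-dihydroxyethyl]butanedioate | COC(=O)[C@H](CC(=O)OC(C)(C)C)[C@H](O)CO | intermediate
5 | 4-tert-butyl 1-methyl (2R)-2-[(1S)-1,2-bis(tert-butyldimethylsilyloxy)ethyl]butanedioate | COC(=O)[C@H](CC(=O)OC(C)(C)C)[C@H](O[Si](C)(C)C(C)(C)C)CO[Si](C)(C)C(C)(C)C | intermediate
6 | tert-butyl (3S,4S)-4,5-bis(tert-butyldimethylsilyloxy)-3-(hydroxymethyl)pentanoate | OC[C@H](CC(=O)OC(C)(C)C)[C@H](O[Si](C)(C)C(C)(C)C)CO[Si](C)(C)C(C)(C)C | intermediate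
7 | tert-butyl (3S,4S)-3-(acetoxymethyl)-4,5-bis(tert-butyldimethylsilyloxy)pentanoate | CC(=O)OC[C@H](CC(=O)OC(C)(C)C)[C@H](O[Si](C)(C)C(C)(C)C)CO[Si](C)(C)C(C)(C)C | intermediate
8 | tert-butyl (3S,4S)-3-(acetoxymethyl)-4-(tert-butyldimethylsilyloxy)-5-hydroxypentanoate | CC(=O)OC[C@H](CC(=O)OC(C)(C)C)[C@H](O[Si](C)(C)C(C)(C)C)CO | intermediate
9 | trimethyl phosphonoacetate | COC(=O)CP(=O)(OC)OC | starting material
10 | primary triflate of 8: tert-butyl (3S,4S)-3-(acetoxymethyl)-4-(tert-butyldimethylsilyloxy)-5-(trifluoromethylsulfonyloxy)pentanoate | CC(=O)OC[C@H](CC(=O)OC(C)(C)C)[C@H](O[Si](C)(C)C(C)(C)C)COS(=O)(=O)C(F)(F)F | intermediate (not isolated)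
11 | 1-tert-butyl 7-methyl (3S,4R)-3-(acetoxymethyl)-4-(tert-butyldimethylsilyloxy)-6-(dimethoxyphosphoryl)heptanedioate, both C6 epimers | CC(=O)OC[C@H](CC(=O)OC(C)(C)C)[C@H](O[Si](C)(C)C(C)(C)C)CC(C(=O)OC)P(=O)(OC)OC | intermediate
12 | 4-pentyn-1-ol | C#CCCCO | starting material
13 | 4-pentynal | C#CCCC=O | intermediate
14 | 1-tert-butyl 7-methyl (3S,4R,6E)-3-(acetoxymethyl)-4-(tert-butyldimethylsilyloxy)-6-(pent-4-yn-1-ylidene)heptanedioate | CC(=O)OC[C@H](CC(=O)OC(C)(C)C)[C@H](O[Si](C)(C)C(C)(C)C)C/C(C(=O)OC)=C\CCC#C | intermediate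
15 | 1-tert-butyl 7-methyl (3S,4R,6E)-4-(tert-butyldimethylsilyloxy)-3-(hydroxymethyl)-6-(pent-4-yn-1-ylidene)heptanedioate | OC[C@H](CC(=O)OC(C)(C)C)[C@H](O[Si](C)(C)C(C)(C)C)C/C(C(=O)OC)=C\CCC#C | intermediate
16 | 1-tert-butyl 7-methyl (3R,4R,6E)-4-(tert-butyldimethylsilyloxy)-3-formyl-6-(pent-4-yn-1-ylidene)heptanedioate (open-chain ynal) | O=C[C@H](CC(=O)OC(C)(C)C)[C@H](O[Si](C)(C)C(C)(C)C)C/C(C(=O)OC)=C\CCC#C | intermediate
17 | dimethylzinc | C[Zn]C | starting material
18 | methylzinc alkoxide of 19 (C6–O–ZnCH3) | CC(C)(C)[Si](C)(C)O[C@@H]1C/C(C(=O)OC)=C\CC/C(C)=C/[C@@H](O[Zn]C)[C@@H]1CC(=O)OC(C)(C)C | intermediate (not isolated)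
19 | methyl (1(10)E,4E,6R,7S,8R)-8-(tert-butyldimethylsilyloxy)-6-hydroxy-4-methyl-7-(2-tert-butoxy-2-oxoethyl)cyclodeca-1(10),4-diene-10-carboxylate (germacrane locants; C1=C10 cis in the ring, C4=C5 trans in the ring) | CC(C)(C)[Si](C)(C)O[C@@H]1C/C(C(=O)OC)=C\CC/C(C)=C/[C@@H](O)[C@@H]1CC(=O)OC(C)(C)C | intermediate
20 | methyl (1(10)E,4E,6R,7S,8R)-8-(tert-butyldimethylsilyloxy)-13-norgermacra-1(10),4-dien-12,6-olid-14-oate (trans-fused γ-lactone) | CC(C)(C)[Si](C)(C)O[C@@H]1C/C(C(=O)OC)=C\CC/C(C)=C/[C@H]2OC(=O)C[C@@H]21 | intermediate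
21 | methyl (1(10)E,4E,6R,7S,8R)-8-(tert-butyldimethylsilyloxy)-13-(dimethylamino)-11,13-dihydrogermacra-1(10),4-dien-12,6-olid-14-oate, C11 epimers | CC(C)(C)[Si](C)(C)O[C@@H]1C/C(C(=O)OC)=C\CC/C(C)=C/[C@H]2OC(=O)C(CN(C)C)[C@@H]21 | intermediate
22 | trimethylammonium iodide of 21 | CC(C)(C)[Si](C)(C)O[C@@H]1C/C(C(=O)OC)=C\CC/C(C)=C/[C@H]2OC(=O)C(C[N+](C)(C)C)[C@@H]21.[I-] | intermediate (not isolated)
23 | methyl (1(10)E,4E,6R,7S,8R)-8-(tert-butyldimethylsilyloxy)germacra-1(10),4,11(13)-trien-12,6-olid-14-oate | CC(C)(C)[Si](C)(C)O[C@@H]1C/C(C(=O)OC)=C\CC/C(C)=C/[C@H]2OC(=O)C(=C)[C@@H]21 | intermediate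
24 | methyl (1(10)E,4E,6R,7R,8R)-8-hydroxygermacra-1(10),4,11(13)-trien-12,6-olid-14-oate | O[C@@H]1C/C(C(=O)OC)=C\CC/C(C)=C/[C@H]2OC(=O)C(=C)[C@@H]21 | intermediate
25 | methyl (1(10)E,4E,6R,7R,8R)-8-(methacryloyloxy)germacra-1(10),4,11(13)-trien-12,6-olid-14-oate (CNP0317149.1) | C=C(C)C(=O)O[C@@H]1C/C(C(=O)OC)=C\CC/C(C)=C/[C@H]2OC(=O)C(=C)[C@@H]21 | target

## Step count and risks

Total: 17 steps. Longest linear sequence: 16 steps (steps 1–7 and 9–17; step 8 is a one-step side branch).

Steps most likely to fail: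

1. Step 12. The ten-membered closure may lose to intermolecular coupling and oligomerisation, to direct methyl transfer from zinc to the aldehyde, to carbene-induced aldehyde side reactions, to closure in the exo mode, or to poor facial selectivity at C6. The fallback uses known chemistry, sets out from 12 and 11 and comes back at 19. Zirconium-catalysed carboalumination of 12 (AlMe3, Cp2ZrCl2, CH2Cl2; then I2) should give (E)-5-iodo-4-methylpent-4-en-1-ol F1, and Dess–Martin oxidation the aldehyde (E)-5-iodo-4-methylpent-4-enal F2. Horner–Wadsworth–Emmons reaction of 11 with F2 gives the vinyl iodide enoate F3, methanolysis of the acetate the alcohol F4, and oxidation the iodo aldehyde F5. A Nozaki–Hiyama–Kishi ring closure (CrCl2, NiCl2 cat., DMSO/THF, high dilution) then forms C5–C6 and gives 19. The E olefin is carried in from F1, and C6 is again set under Felkin–Anh control by C7.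

2. Step 13. Ionisation of the allylic C6 alcohol, transannular reaction of the cyclodecadiene or loss of the silyl ether may occur under acid before the lactone closes. The fallback sets out from 19 and comes back at 20. TMSOTf and 2,6-lutidine in CH2Cl2 at 0 °C convert the tert-butyl ester into its trimethylsilyl ester under buffered conditions and silylate the C6 hydroxyl, giving the bis(trimethylsilyl) derivative F6. Mild aqueous work-up (citric acid, MeOH) gives the hydroxy acid F7, and carbodiimide activation (EDC·HCl, DMAP, CH2Cl2) closes the lactone to 20 without strong acid.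

3. Step 9. Geometric selectivity may be poor in the olefination of the α-branched phosphonate, giving too much of the Z enoate. The fallback sets out from 8 (through triflate 10) and comes back at 14. Methyl (triphenylphosphoranylidene)acetate (2.2 equiv, the second equivalent acting as base) is alkylated on carbon by 10 to give the α-alkylated stabilised ylide F8. A Wittig reaction of F8 with 13 in toluene at 80 °C should give 14, since α-substituted stabilised ylides form trisubstituted enoates with high E selectivity.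

Further compounds
F1 | step 12 | (E)-5-iodo-4-methylpent-4-en-1-ol | C/C(CCCO)=C\I
F2 | step 12 | (E)-5-iodo-4-methylpent-4-enal | C/C(CCC=O)=C\I
F3 | step 12 | 1-tert-butyl 7-methyl (3S,4R,6E)-3-(acetoxymethyl)-4-(tert-butyldimethylsilyloxy)-6-[(4E)-5-iodo-4-methylpent-4-en-1-ylidene]heptanedioate | CC(=O)OC[C@H](CC(=O)OC(C)(C)C)[C@H](O[Si](C)(C)C(C)(C)C)C/C(C(=O)OC)=C\CC/C(C)=C/I
F4 | step 12 | 1-tert-butyl 7-methyl (3S,4R,6E)-4-(tert-butyldimethylsilyloxy)-3-(hydroxymethyl)-6-[(4E)-5-iodo-4-methylpent-4-en-1-ylidene]heptanedioate | OC[C@H](CC(=O)OC(C)(C)C)[C@H](O[Si](C)(C)C(C)(C)C)C/C(C(=O)OC)=C\CC/C(C)=C/I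
F5 | step 12 | 1-tert-butyl 7-methyl (3R,4R,6E)-4-(tert-butyldimethylsilyloxy)-3-formyl-6-[(4E)-5-iodo-4-methylpent-4-en-1-ylidene]heptanedioate | O=C[C@H](CC(=O)OC(C)(C)C)[C@H](O[Si](C)(C)C(C)(C)C)C/C(C(=O)OC)=C\CC/C(C)=C/I
F6 | step 13 | bis(trimethylsilyl) derivative of the seco acid of 19 (C6 trimethylsilyl ether, C12 trimethylsilyl ester) | CC(C)(C)[Si](C)(C)O[C@@H]1C/C(C(=O)OC)=C\CC/C(C)=C/[C@@H](O[Si](C)(C)C)[C@@H]1CC(=O)O[Si](C)(C)C
F7 | step 13 | hydroxy acid: 2-[(6R,7S,8R)-8-(tert-butyldimethylsilyloxy)-6-hydroxy-10-(methoxycarbonyl)-4-methylcyclodeca-1(10),4-dien-7-yl]acetic acid (germacrane locants) | CC(C)(C)[Si](C)(C)O[C@@H]1C/C(C(=O)OC)=C\CC/C(C)=C/[C@@H](O)[C@@H]1CC(=O)O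
F8 | step 9 | 1-tert-butyl 7-methyl (3S,4R)-3-(acetoxymethyl)-4-(tert-butyldimethylsilyloxy)-6-(triphenylphosphoranylidene)heptanedioate | CC(=O)OC[C@H](CC(=O)OC(C)(C)C)[C@H](O[Si](C)(C)C(C)(C)C)CC(C(=O)OC)=P(c1ccccc1)(c1ccccc1)c1ccccc1
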